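**Retrosynthetic overview**
1. Target 30 ⇐ tetrasilyl ether 29 ⇐ open-chain 27: the dihydrofuran (ring E) is closed last, by C2–O bond formation when the ring-B 4-OH traps a benzylic cation trans to the C3 substituent.
2. Ring C (pendant 4-hydroxy-2-pyranone) ⇐ thermolysis of keto-dioxinone 24 ⇐ aldehyde 19 + dioxinone silyl dienol ether 22 (vinylogous Mukaiyama aldol, then oxidation).
3. Key C2–C3 bond: intermolecular Evans syn-aldol between the boron enolate of imide 14 (carrying rings B and D) and aldehyde 2 (ring A); the (R)-oxazolidinone fixes C3.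
4. Imide 14 ⇐ silylated hispidin 6 (C3 reductive alkylation with tert-butyl glyoxylate, O-allylation, auxiliary attachment) ⇐ triacetic acid lactone 3 + aldehyde 2 (vinylogous aldol, dehydration).
5. Ring order: rings A, D and B are bought (protocatechualdehyde, triacetic acid lactone); ring C is built in step 15; ring E is closed in step 17.

Assumption: the (2R,3R) configuration in the SMILES is the trans-2,3-dihydrofuran (hypholomine B); common reagents (LiN(iPr)2 solution, silylating agents, tert-butyl glyoxylate) are bought.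
Shorthand in names: TBS = tert-butyldimethylsilyl; Ar = 3,4-bis(TBS-oxy)phenyl; PyB = 4-(allyloxy)-6-[(E)-2-Ar-ethenyl]-2-oxo-2H-pyran-3-yl.

**Step 1**
Reactants: 1 3,4-dihydroxybenzaldehyde
Product: 2 3,4-bis(TBS-oxy)benzaldehyde
Conditions: TBSCl (2.4 equiv), imidazole (5 equiv), DMF, 20 °C
Reagents that add atoms: tert-butyldimethylsilyl chloride, CC(C)(C)[Si](C)(C)Cl
Why: Imidazole-promoted silylation of both phenols is a standard protection that creates no stereocentre.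

**Step 2**
Reactants: 3 4-hydroxy-6-methyl-2H-pyran-2-one (triacetic acid lactone); 2 3,4-bis(TBS-oxy)benzaldehyde
Product: 5 (±)-6-(2-Ar-2-hydroxyethyl)-4-hydroxy-2H-pyran-2-one, via TAL dianion 4 (not isolated)
Conditions: LiN(iPr)2 (2.3 equiv), THF, −78 °C; then 2, −78 to −20 °C; 1 M HCl
Reagents that add atoms: none
Why: The O,C-dianion reacts at its more basic C6-methylene carbon with the aldehyde in a vinylogous aldol addition, and the racemic carbinol centre so formed is destroyed by the dehydration in step 3.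

**Step 3**
Reactants: 5 (±)-6-(2-Ar-2-hydroxyethyl)-4-hydroxy-2H-pyran-2-one
Product: 6 6-[(E)-2-Ar-ethenyl]-4-hydroxy-2H-pyran-2-one
Conditions: TsOH·H2O (10 mol%), 1,2-dichloroethane, 70 °C
Reagents that add atoms: none
Why: Acid-catalysed E1 dehydration through the para-silyloxy-stabilised benzylic cation gives the fully conjugated (E)-styrylpyranone as the thermodynamic alkene.

**Step 4**
Reactants: 6 6-[(E)-2-Ar-ethenyl]-4-hydroxy-2H-pyran-2-one; 7 tert-butyl glyoxylate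
Product: 9 tert-butyl 2-{6-[(E)-2-Ar-ethenyl]-4-hydroxy-2-oxo-2H-pyran-3-yl}acetate, via Knoevenagel alkylidene 8 (not isolated)
Conditions: L-proline (20 mol%), Hantzsch ester (1.1 equiv), CH2Cl2, 20 °C
Reagents that add atoms: none
Why: In this organocatalytic reductive alkylation, Knoevenagel condensation at the nucleophilic C3 of the 4-hydroxypyranone gives alkylidene 8, which is reduced at once by conjugate hydride transfer from the Hantzsch ester, so alkylation occurs on carbon only.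

**Step 5**
Reactants: 9 tert-butyl 2-{6-[(E)-2-Ar-ethenyl]-4-hydroxy-2-oxo-2H-pyran-3-yl}acetate
Product: 10 tert-butyl 2-PyB-acetate
Conditions: allyl alcohol (1.5 equiv), PPh3, DIAD, THF, 0 to 20 °C
Reagents that add atoms: allyl alcohol, C=CCO
Why: Mitsunobu O-alkylation of the acidic vinylogous acid takes place on O4 to give the 4-alkoxy-2-pyranone, which masks the enol for the enolate chemistry that follows.

**Step 6**
Reactants: 10 tert-butyl 2-PyB-acetate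
Product: 11 2-PyB-acetic acid
Conditions: TFA/CH2Cl2 (1:4), 0 to 20 °C
Reagents that add atoms: none
Why: Acidolysis of the tert-butyl ester by E1 loss of isobutene leaves the aryl silyl ethers, the allyl enol ether and the styryl group untouched.

**Step 7**
Reactants: 11 2-PyB-acetic acid; 12 (R)-4-benzyl-1,3-oxazolidin-2-one
Product: 14 (R)-4-benzyl-3-(2-PyB-acetyl)-1,3-oxazolidin-2-one, via mixed pivalic anhydride 13 (not isolated)
Conditions: pivaloyl chloride (1.1 equiv), Et3N (2.5 equiv), THF, −20 °C; then 12, LiCl (1.2 equiv), 20 °C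
Reagents that add atoms: none
Why: N-Acylation of the oxazolidinone through the mixed pivalic anhydride under LiCl and Et3N is a mild protocol for arylacetic-type acids and creates no new stereocentre.

**Step 8**
Reactants: 14 (R)-4-benzyl-3-(2-PyB-acetyl)-1,3-oxazolidin-2-one; 2 3,4-bis(TBS-oxy)benzaldehyde
Product: 16 (R)-4-benzyl-3-[(2R,3R)-3-Ar-3-hydroxy-2-PyB-propanoyl]-1,3-oxazolidin-2-one, via (Z)-boron enolate 15 (not isolated)
Conditions: nBu2BOTf (1.3 equiv), iPr2NEt (1.5 equiv), CH2Cl2, 0 °C; then 2, −78 to 0 °C; pH 7 buffer (NaH2PO4/Na2HPO4), MeOH, 30% H2O2, 0 °C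
Reagents that add atoms: none
Why: In this Evans syn-aldol reaction the (Z)-boron enolate reacts through a Zimmerman–Traxler chair on the face away from the benzyl group of the (R)-auxiliary, which fixes the future C3 centre as R and gives the 2,3-syn (2R,3R) adduct (the carbinol centre formed here is re-set in step 17).

**Step 9**
Reactants: 16 (R)-4-benzyl-3-[(2R,3R)-3-Ar-3-hydroxy-2-PyB-propanoyl]-1,3-oxazolidin-2-one
Product: 17 (R)-4-benzyl-3-[(2R,3R)-3-Ar-2-PyB-3-(TBS-oxy)propanoyl]-1,3-oxazolidin-2-one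
Conditions: TBSOTf (1.5 equiv), 2,6-lutidine (2.5 equiv), CH2Cl2, −78 to 0 °C
Reagents that add atoms: tert-butyldimethylsilyl triflate, CC(C)(C)[Si](C)(C)OS(=O)(=O)C(F)(F)F
Why: Silylation of the hindered benzylic alcohol with the silyl triflate and a hindered pyridine base blocks retro-aldol cleavage and β-elimination in the steps that follow.

**Step 10**
Reactants: 17 (R)-4-benzyl-3-[(2R,3R)-3-Ar-2-PyB-3-(TBS-oxy)propanoyl]-1,3-oxazolidin-2-one
Product: 18 (2S,3R)-3-Ar-2-PyB-3-(TBS-oxy)propan-1-ol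
Conditions: LiBH4 (2 equiv), H2O (2 equiv), Et2O, 0 °C
Reagents that add atoms: none
Why: Reductive removal of the auxiliary with LiBH4 attacks the activated exocyclic imide carbonyl much faster than the 2-pyranone, which is a poorly electrophilic vinylogous carbonate, and leaves both stereocentres untouched (the descriptor changes only by priority).

**Step 11**
Reactants: 18 (2S,3R)-3-Ar-2-PyB-3-(TBS-oxy)propan-1-ol
Product: 19 (2R,3R)-3-Ar-2-PyB-3-(TBS-oxy)propanal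
Conditions: Dess–Martin periodinane (1.3 equiv), NaHCO3, CH2Cl2, 0 to 20 °C; used crude
Reagents that add atoms: none
Why: Buffered Dess–Martin oxidation gives the α-branched aldehyde under neutral conditions so that the epimerisable C2 centre is kept.

**Step 12**
Reactants: 20 2,2,6-trimethyl-4H-1,3-dioxin-4-one
Product: 22 2,2-dimethyl-4-methylidene-6-(trimethylsilyloxy)-4H-1,3-dioxine, via lithium dienolate 21 (not isolated)
Conditions: LiN(iPr)2 (1.1 equiv), THF, −78 °C; then TMSCl (1.2 equiv), −78 to 0 °C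
Reagents that add atoms: chlorotrimethylsilane, C[Si](C)(C)Cl
Why: Kinetic γ-deprotonation of the dioxinone and O-silylation of the lithium dienolate give the silyl dienol ether needed for a non-basic vinylogous aldol reaction.

**Step 13**
Reactants: 19 (2R,3R)-3-Ar-2-PyB-3-(TBS-oxy)propanal; 22 2,2-dimethyl-4-methylidene-6-(trimethylsilyloxy)-4H-1,3-dioxine
Product: 23 6-[(2RS,3S,4R)-4-Ar-2-hydroxy-3-PyB-4-(TBS-oxy)butyl]-2,2-dimethyl-4H-1,3-dioxin-4-one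
Conditions: 22 (2 equiv), BF3·OEt2 (1.2 equiv), CH2Cl2, −78 °C; aqueous NaHCO3
Reagents that add atoms: none
Why: Vinylogous Mukaiyama aldol addition through the γ-carbon of the silyl dienol ether under Lewis-acid activation at −78 °C extends the chain by four carbons without base, so the α-centre is not epimerised, and the new carbinol centre forms as a mixture that is oxidised away in step 14.

**Step 14**
Reactants: 23 6-[(2RS,3S,4R)-4-Ar-2-hydroxy-3-PyB-4-(TBS-oxy)butyl]-2,2-dimethyl-4H-1,3-dioxin-4-one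
Product: 24 6-[(3R,4R)-4-Ar-2-oxo-3-PyB-4-(TBS-oxy)butyl]-2,2-dimethyl-4H-1,3-dioxin-4-one
Conditions: Dess–Martin periodinane (1.5 equiv), NaHCO3, CH2Cl2, 20 °C
Reagents that add atoms: none
Why: Dess–Martin oxidation of the secondary alcohol gives the β-keto-dioxinone, a masked 3,5-diketo acid, under neutral conditions.

**Step 15**
Reactants: 24 6-[(3R,4R)-4-Ar-2-oxo-3-PyB-4-(TBS-oxy)butyl]-2,2-dimethyl-4H-1,3-dioxin-4-one
Product: 26 6-[(1R,2R)-2-Ar-1-PyB-2-(TBS-oxy)ethyl]-4-hydroxy-2H-pyran-2-one, via acylketene 25 (not isolated)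
Conditions: toluene (0.01 M), 110 °C, 45 min
Reagents that add atoms: none
Why: Thermal retro-[4+2] loss of acetone unmasks an acylketene that is captured by the enol oxygen of the neighbouring ketone in a six-membered lactonisation, which gives the 4-hydroxy-2-pyranone of ring C under neutral conditions with the C3 centre intact.

**Step 16**
Reactants: 26 6-[(1R,2R)-2-Ar-1-PyB-2-(TBS-oxy)ethyl]-4-hydroxy-2H-pyran-2-one
Product: 27 6-[(1R,2R)-2-Ar-1-{6-[(E)-2-Ar-ethenyl]-4-hydroxy-2-oxo-2H-pyran-3-yl}-2-(TBS-oxy)ethyl]-4-hydroxy-2H-pyran-2-one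
Conditions: Pd(PPh3)4 (5 mol%), morpholine (5 equiv), THF, 20 °C; aqueous citric acid work-up
Reagents that add atoms: none
Why: In this Tsuji–Trost deallylation zerovalent palladium ionises the allyl vinylogous ester to a π-allyl complex that is captured by the excess amine, which frees the ring-B 4-hydroxyl while the silyl ethers stay in place.

**Step 17**
Reactants: 27 6-[(1R,2R)-2-Ar-1-{6-[(E)-2-Ar-ethenyl]-4-hydroxy-2-oxo-2H-pyran-3-yl}-2-(TBS-oxy)ethyl]-4-hydroxy-2H-pyran-2-one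
Product: 29 (2R,3R)-2-Ar-6-[(E)-2-Ar-ethenyl]-3-(4-hydroxy-2-oxo-2H-pyran-6-yl)-2,3-dihydro-4H-furo[3,2-c]pyran-4-one, via benzylic cation 28 (not isolated)
Conditions: TFA (5 vol%), CH2Cl2 (0.005 M), 0 °C, stopped at full conversion
Reagents that add atoms: none
Why: Acid ionises the benzylic silyl ether to a para-silyloxy-stabilised cation that is trapped 5-exo by the ring-B 4-hydroxyl in a reversible cyclisation, which leads to the more stable furo[3,2-c]pyran-4-one isomer and places the aryl group trans to the ring-C substituent, so the (R) centre at C3 dictates (R) at C2.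

**Step 18**
Reactants: 29 (2R,3R)-2-Ar-6-[(E)-2-Ar-ethenyl]-3-(4-hydroxy-2-oxo-2H-pyran-6-yl)-2,3-dihydro-4H-furo[3,2-c]pyran-4-one
Product: 30 (2R,3R)-2-(3,4-dihydroxyphenyl)-6-[(E)-2-(3,4-dihydroxyphenyl)ethenyl]-3-(4-hydroxy-2-oxo-2H-pyran-6-yl)-2,3-dihydro-4H-furo[3,2-c]pyran-4-one
Conditions: HF·pyridine, pyridine/THF, 0 to 20 °C, argon
Reagents that add atoms: none
Why: Fluoride cleaves the four aryl silyl ethers under mildly acidic conditions that the catechols, the pyranones and the benzylic ether tolerate, and no stereocentre is touched.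

**Compound list**
1 | 3,4-dihydroxybenzaldehyde | O=Cc1ccc(O)c(O)c1 | starting material
2 | 3,4-bis(TBS-oxy)benzaldehyde | O=Cc1ccc(O[Si](C)(C)C(C)(C)C)c(O[Si](C)(C)C(C)(C)C)c1 | intermediate
3 | 4-hydroxy-6-methyl-2H-pyran-2-one | Cc1cc(O)cc(=O)o1 | starting material
4 | dilithium O4,C7-dianion of 3 | [Li+].[Li+].[CH2-]c1cc([O-])cc(=O)o1 | intermediate
5 | (±)-6-(2-Ar-2-hydroxyethyl)-4-hydroxy-2H-pyran-2-one | OC(Cc1cc(O)cc(=O)o1)c1ccc(O[Si](C)(C)C(C)(C)C)c(O[Si](C)(C)C(C)(C)C)c1 | intermediate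
6 | 6-[(E)-2-Ar-ethenyl]-4-hydroxy-2H-pyran-2-one | O=c1cc(O)cc(/C=C/c2ccc(O[Si](C)(C)C(C)(C)C)c(O[Si](C)(C)C(C)(C)C)c2)o1 | intermediate
7 | tert-butyl glyoxylate | O=CC(=O)OC(C)(C)C | starting material
8 | tert-butyl 2-{6-[(E)-2-Ar-ethenyl]-2,4-dioxo-2H-pyran-3(4H)-ylidene}acetate | CC(C)(C)OC(=O)C=C1C(=O)C=C(/C=C/c2ccc(O[Si](C)(C)C(C)(C)C)c(O[Si](C)(C)C(C)(C)C)c2)OC1=O | intermediate
9 | tert-butyl 2-{6-[(E)-2-Ar-ethenyl]-4-hydroxy-2-oxo-2H-pyran-3-yl}acetate | CC(C)(C)OC(=O)Cc1c(O)cc(/C=C/c2ccc(O[Si](C)(C)C(C)(C)C)c(O[Si](C)(C)C(C)(C)C)c2)oc1=O | intermediate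
10 | tert-butyl 2-PyB-acetate | CC(C)(C)OC(=O)Cc1c(OCC=C)cc(/C=C/c2ccc(O[Si](C)(C)C(C)(C)C)c(O[Si](C)(C)C(C)(C)C)c2)oc1=O | intermediate
11 | 2-PyB-acetic acid | OC(=O)Cc1c(OCC=C)cc(/C=C/c2ccc(O[Si](C)(C)C(C)(C)C)c(O[Si](C)(C)C(C)(C)C)c2)oc1=O | intermediate
12 | (R)-4-benzyl-1,3-oxazolidin-2-one | O=C1N[C@H](Cc2ccccc2)CO1 | starting material
13 | mixed pivalic anhydride of 11 | CC(C)(C)C(=O)OC(=O)Cc1c(OCC=C)cc(/C=C/c2ccc(O[Si](C)(C)C(C)(C)C)c(O[Si](C)(C)C(C)(C)C)c2)oc1=O | intermediate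
14 | (R)-4-benzyl-3-(2-PyB-acetyl)-1,3-oxazolidin-2-one | O=C(Cc1c(OCC=C)cc(/C=C/c2ccc(O[Si](C)(C)C(C)(C)C)c(O[Si](C)(C)C(C)(C)C)c2)oc1=O)N1[C@H](Cc2ccccc2)COC1=O | intermediate
15 | (Z)-di-n-butylboron enolate of 14 | CCCCB(CCCC)O/C(=C\c1c(OCC=C)cc(/C=C/c2ccc(O[Si](C)(C)C(C)(C)C)c(O[Si](C)(C)C(C)(C)C)c2)oc1=O)N1[C@H](Cc2ccccc2)COC1=O | intermediate
16 | (R)-4-benzyl-3-[(2R,3R)-3-Ar-3-hydroxy-2-PyB-propanoyl]-1,3-oxazolidin-2-one | O=C([C@@H]([C@@H](O)c1ccc(O[Si](C)(C)C(C)(C)C)c(O[Si](C)(C)C(C)(C)C)c1)c1c(OCC=C)cc(/C=C/c2ccc(O[Si](C)(C)C(C)(C)C)c(O[Si](C)(C)C(C)(C)C)c2)oc1=O)N1[C@H](Cc2ccccc2)COC1=O | intermediate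
17 | (R)-4-benzyl-3-[(2R,3R)-3-Ar-2-PyB-3-(TBS-oxy)propanoyl]-1,3-oxazolidin-2-one | O=C([C@@H]([C@@H](O[Si](C)(C)C(C)(C)C)c1ccc(O[Si](C)(C)C(C)(C)C)c(O[Si](C)(C)C(C)(C)C)c1)c1c(OCC=C)cc(/C=C/c2ccc(O[Si](C)(C)C(C)(C)C)c(O[Si](C)(C)C(C)(C)C)c2)oc1=O)N1[C@H](Cc2ccccc2)COC1=O | intermediate
18 | (2S,3R)-3-Ar-2-PyB-3-(TBS-oxy)propan-1-ol | OC[C@@H]([C@@H](O[Si](C)(C)C(C)(C)C)c1ccc(O[Si](C)(C)C(C)(C)C)c(O[Si](C)(C)C(C)(C)C)c1)c1c(OCC=C)cc(/C=C/c2ccc(O[Si](C)(C)C(C)(C)C)c(O[Si](C)(C)C(C)(C)C)c2)oc1=O | intermediate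
19 | (2R,3R)-3-Ar-2-PyB-3-(TBS-oxy)propanal | O=C[C@@H]([C@@H](O[Si](C)(C)C(C)(C)C)c1ccc(O[Si](C)(C)C(C)(C)C)c(O[Si](C)(C)C(C)(C)C)c1)c1c(OCC=C)cc(/C=C/c2ccc(O[Si](C)(C)C(C)(C)C)c(O[Si](C)(C)C(C)(C)C)c2)oc1=O | intermediate
20 | 2,2,6-trimethyl-4H-1,3-dioxin-4-one | CC1=CC(=O)OC(C)(C)O1 | starting material
21 | lithium dienolate of 20 | [Li+].C=C1C=C([O-])OC(C)(C)O1 | intermediate
22 | 2,2-dimethyl-4-methylidene-6-(trimethylsilyloxy)-4H-1,3-dioxine | C=C1C=C(O[Si](C)(C)C)OC(C)(C)O1 | intermediate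
23 | 6-[(2RS,3S,4R)-4-Ar-2-hydroxy-3-PyB-4-(TBS-oxy)butyl]-2,2-dimethyl-4H-1,3-dioxin-4-one | CC1(C)OC(=O)C=C(CC(O)[C@@H]([C@@H](O[Si](C)(C)C(C)(C)C)c2ccc(O[Si](C)(C)C(C)(C)C)c(O[Si](C)(C)C(C)(C)C)c2)c2c(OCC=C)cc(/C=C/c3ccc(O[Si](C)(C)C(C)(C)C)c(O[Si](C)(C)C(C)(C)C)c3)oc2=O)O1 | intermediate
24 | 6-[(3R,4R)-4-Ar-2-oxo-3-PyB-4-(TBS-oxy)butyl]-2,2-dimethyl-4H-1,3-dioxin-4-one | CC1(C)OC(=O)C=C(CC(=O)[C@@H]([C@@H](O[Si](C)(C)C(C)(C)C)c2ccc(O[Si](C)(C)C(C)(C)C)c(O[Si](C)(C)C(C)(C)C)c2)c2c(OCC=C)cc(/C=C/c3ccc(O[Si](C)(C)C(C)(C)C)c(O[Si](C)(C)C(C)(C)C)c3)oc2=O)O1 | intermediate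
25 | (6R,7R)-7-Ar-6-PyB-7-(TBS-oxy)-3,5-dioxohept-1-en-1-one (acylketene) | O=C=CC(=O)CC(=O)[C@@H]([C@@H](O[Si](C)(C)C(C)(C)C)c1ccc(O[Si](C)(C)C(C)(C)C)c(O[Si](C)(C)C(C)(C)C)c1)c1c(OCC=C)cc(/C=C/c2ccc(O[Si](C)(C)C(C)(C)C)c(O[Si](C)(C)C(C)(C)C)c2)oc1=O | intermediate
26 | 6-[(1R,2R)-2-Ar-1-PyB-2-(TBS-oxy)ethyl]-4-hydroxy-2H-pyran-2-one | O=c1cc(O)cc([C@@H]([C@@H](O[Si](C)(C)C(C)(C)C)c2ccc(O[Si](C)(C)C(C)(C)C)c(O[Si](C)(C)C(C)(C)C)c2)c2c(OCC=C)cc(/C=C/c3ccc(O[Si](C)(C)C(C)(C)C)c(O[Si](C)(C)C(C)(C)C)c3)oc2=O)o1 | intermediate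
27 | 6-[(1R,2R)-2-Ar-1-{6-[(E)-2-Ar-ethenyl]-4-hydroxy-2-oxo-2H-pyran-3-yl}-2-(TBS-oxy)ethyl]-4-hydroxy-2H-pyran-2-one | O=c1cc(O)cc([C@@H]([C@@H](O[Si](C)(C)C(C)(C)C)c2ccc(O[Si](C)(C)C(C)(C)C)c(O[Si](C)(C)C(C)(C)C)c2)c2c(O)cc(/C=C/c3ccc(O[Si](C)(C)C(C)(C)C)c(O[Si](C)(C)C(C)(C)C)c3)oc2=O)o1 | intermediate
28 | benzylic cation from 27 (C1 configuration of 27 kept) | O=c1cc(O)cc([C@@H]([CH+]c2ccc(O[Si](C)(C)C(C)(C)C)c(O[Si](C)(C)C(C)(C)C)c2)c2c(O)cc(/C=C/c3ccc(O[Si](C)(C)C(C)(C)C)c(O[Si](C)(C)C(C)(C)C)c3)oc2=O)o1 | intermediate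
29 | (2R,3R)-2-Ar-6-[(E)-2-Ar-ethenyl]-3-(4-hydroxy-2-oxo-2H-pyran-6-yl)-2,3-dihydro-4H-furo[3,2-c]pyran-4-one | O=c1cc(O)cc([C@@H]2c3c(cc(/C=C/c4ccc(O[Si](C)(C)C(C)(C)C)c(O[Si](C)(C)C(C)(C)C)c4)oc3=O)O[C@H]2c2ccc(O[Si](C)(C)C(C)(C)C)c(O[Si](C)(C)C(C)(C)C)c2)o1 | intermediate
30 | (2R,3R)-2-(3,4-dihydroxyphenyl)-6-[(E)-2-(3,4-dihydroxyphenyl)ethenyl]-3-(4-hydroxy-2-oxo-2H-pyran-6-yl)-2,3-dihydro-4H-furo[3,2-c]pyran-4-one (CNP0229149.3) | O=c1cc(O)cc([C@@H]2c3c(cc(/C=C/c4ccc(O)c(O)c4)oc3=O)O[C@H]2c2ccc(O)c(O)c2)o1 | target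

**Totals**
Total step count: 18. Longest linear sequence: 17 steps (steps 1–11 and 13–18 from 1; step 12 is a one-step side branch).

**Steps most likely to fail, with fallbacks**

Step 8 (key aldol). The Lewis-basic pyranone carbonyl may sequester the boron triflate, and the adduct of an electron-rich aldehyde is prone to retro-aldol cleavage. The fallback sets out from acid 11 and comes back at aldehyde 19. Acid 11 is coupled (EDC·HCl, DMAP, CH2Cl2) with bought (R)-4-benzyl-1,3-thiazolidine-2-thione to give the N-acyl thiazolidinethione F1. Soft enolisation with TiCl4, iPr2NEt and N-methyl-2-pyrrolidinone in CH2Cl2 at −78 °C, then aldehyde 2, gives the Evans-syn (2R,3R) aldol thioimide F2 through a titanium enolate. TBSOTf and 2,6-lutidine give its TBS ether F3, which iBu2AlH at −78 °C reduces directly to 19, so that 16–18 are bypassed.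

Step 13 (vinylogous Mukaiyama aldol). Aldehyde 19 is α-epimerisable, and BF3·OEt2 may ionise the benzylic silyl ether. The fallback sets out from imide 17 and comes back at pyranone 26, avoiding both the aldehyde and the Lewis acid. LiOH and H2O2 (THF/H2O, 0 °C) cleave the auxiliary to give the carboxylic acid F4. 1-Chloro-N,N,2-trimethylprop-1-en-1-amine (CH2Cl2, 0 °C) converts it under neutral conditions into the acid chloride F5. Bought 1-methoxy-1,3-bis(trimethylsilyloxy)buta-1,3-diene (CH2Cl2, −78 to 20 °C, no Lewis acid, aqueous work-up) is C-acylated at its terminal carbon in a silyl-Claisen condensation to give the methyl 3,5-dioxoheptanoate F6. DBU in toluene at 20 °C lactonises F6 to 26.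

Step 17 (ring E closure). Under TFA the cation may lose the C3 proton (erosion of the C3 centre on re-protonation), be attacked by the nucleophilic C3 of ring C, or close through the lactone oxygen. The fallback sets out from 27 and comes back at target 30, replacing cation chemistry by a neutral quinone methide. HF·pyridine (pyridine/THF) removes all five silyl groups first to give the seco-hexol F7. Gentle warming of F7 in MeCN/H2O with a trace of acetic acid lets the para-hydroxybenzylic alcohol lose water to the para-quinone methide F8. The ring-B 4-hydroxyl adds 5-exo (oxa-Michael) to F8, trans to the C3 substituent, giving 30 directly.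

**Further compounds**
F1 | step 8 | (R)-4-benzyl-3-(2-PyB-acetyl)-1,3-thiazolidine-2-thione | O=C(Cc1c(OCC=C)cc(/C=C/c2ccc(O[Si](C)(C)C(C)(C)C)c(O[Si](C)(C)C(C)(C)C)c2)oc1=O)N1[C@H](Cc2ccccc2)CSC1=S
F2 | step 8 | (R)-4-benzyl-3-[(2R,3R)-3-Ar-3-hydroxy-2-PyB-propanoyl]-1,3-thiazolidine-2-thione | O=C([C@@H]([C@@H](O)c1ccc(O[Si](C)(C)C(C)(C)C)c(O[Si](C)(C)C(C)(C)C)c1)c1c(OCC=C)cc(/C=C/c2ccc(O[Si](C)(C)C(C)(C)C)c(O[Si](C)(C)C(C)(C)C)c2)oc1=O)N1[C@H](Cc2ccccc2)CSC1=S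
F3 | step 8 | (R)-4-benzyl-3-[(2R,3R)-3-Ar-2-PyB-3-(TBS-oxy)propanoyl]-1,3-thiazolidine-2-thione | O=C([C@@H]([C@@H](O[Si](C)(C)C(C)(C)C)c1ccc(O[Si](C)(C)C(C)(C)C)c(O[Si](C)(C)C(C)(C)C)c1)c1c(OCC=C)cc(/C=C/c2ccc(O[Si](C)(C)C(C)(C)C)c(O[Si](C)(C)C(C)(C)C)c2)oc1=O)N1[C@H](Cc2ccccc2)CSC1=S
F4 | step 13 | (2R,3R)-3-Ar-2-PyB-3-(TBS-oxy)propanoic acid | OC(=O)[C@@H]([C@@H](O[Si](C)(C)C(C)(C)C)c1ccc(O[Si](C)(C)C(C)(C)C)c(O[Si](C)(C)C(C)(C)C)c1)c1c(OCC=C)cc(/C=C/c2ccc(O[Si](C)(C)C(C)(C)C)c(O[Si](C)(C)C(C)(C)C)c2)oc1=O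
F5 | step 13 | (2R,3R)-3-Ar-2-PyB-3-(TBS-oxy)propanoyl chloride | ClC(=O)[C@@H]([C@@H](O[Si](C)(C)C(C)(C)C)c1ccc(O[Si](C)(C)C(C)(C)C)c(O[Si](C)(C)C(C)(C)C)c1)c1c(OCC=C)cc(/C=C/c2ccc(O[Si](C)(C)C(C)(C)C)c(O[Si](C)(C)C(C)(C)C)c2)oc1=O
F6 | step 13 | methyl (6R,7R)-7-Ar-6-PyB-7-(TBS-oxy)-3,5-dioxoheptanoate | COC(=O)CC(=O)CC(=O)[C@@H]([C@@H](O[Si](C)(C)C(C)(C)C)c1ccc(O[Si](C)(C)C(C)(C)C)c(O[Si](C)(C)C(C)(C)C)c1)c1c(OCC=C)cc(/C=C/c2ccc(O[Si](C)(C)C(C)(C)C)c(O[Si](C)(C)C(C)(C)C)c2)oc1=O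
F7 | step 17 | 6-[(1R,2R)-2-(3,4-dihydroxyphenyl)-1-{6-[(E)-2-(3,4-dihydroxyphenyl)ethenyl]-4-hydroxy-2-oxo-2H-pyran-3-yl}-2-hydroxyethyl]-4-hydroxy-2H-pyran-2-one | O=c1cc(O)cc([C@@H]([C@@H](O)c2ccc(O)c(O)c2)c2c(O)cc(/C=C/c3ccc(O)c(O)c3)oc2=O)o1
F8 | step 17 | para-quinone methide of F7 (ring A as 3-hydroxy-4-oxocyclohexa-2,5-dien-1-ylidene, C1 configuration of F7 kept) | O=c1cc(O)cc([C@@H](C=C2C=CC(=O)C(O)=C2)c2c(O)cc(/C=C/c3ccc(O)c(O)c3)oc2=O)o1
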